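All runs are calculated with made-up constants, noise included.

Don't take a flattening curve for equilibrium, for Tuesday's last two readings differ by 1.6 percentage points against a scatter of 1 point, so they can't tell a finished flask from a slow one.

| flask | starting complex | incoming ligand | leaving ligand | remark | time |
|---|---|---|---|---|---|
| Monday's | 0.020 M | 0.68 equiv | 1 equiv | run made earlier |  |
| Tuesday's | 0.020 M | 1.7 equiv | 1 equiv | run made earlier |  |
| dusk | 0.020 M | 1.00 equiv | 1.00 equiv |  | 3.0 d |
| noon | 0.020 M | 2.00 equiv | 1.00 equiv |  | 3.0 d |
| dawn | 0.020 M | 2.50 equiv | 1.00 equiv |  | 3.0 d |

- Monday's (time / h: complex with one exchanged / %): 6.00: 8.5; 12.0: 13.0; 20.0: 17.2; 25.0: 21.0; 30.0: 21.7; 40.0: 22.3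
- Tuesday's (time / h: complex with one exchanged / %): 2.50: 7.9; 8.00: 20.1; 12.0: 22.3; 20.0: 27.5; 30.0: 33.6; 40.0: 35.2

(readings scatter by 1 percentage point)

- the analysis behind the earlier runs scatters by 1 percentage point, standard deviation
- what may be going on: complex with one exchanged + incoming ligand <-> leaving ligand + complex with two exchanged; 2 incoming ligand -> self-condensation product; leaving ligand -> by-product carried off; complex with one exchanged -> over-reaction product; starting complex + incoming ligand <-> leaving ligand + complex with one exchanged

1. final complex with one exchanged, as a percentage of the starting complex charged, for each flask in turn (dusk, noon, dawn)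

Clock the first exchange instead, using Tuesday's earliest reading, 7.9 % of complex with one exchanged after 2.50 h. Treat that step as pseudo-first-order and define the half-clock 1.55 d: the first-order half-life of the starting complex with the rate constant read from that one reading, with [incoming ligand] held at its charge, here scaled to the dusk charge. Count the 3.0 d of the dusk flask as 1.94 half-clocks, a rough measure, since the clock sets aside the return step and the falling [incoming ligand]. Expect the dusk flask to be still moving at the asked time, a reckoning of your own that differs from the forecast, which holds that “72 h should reach equilibrium” and gives 29 %, 40 % and 43 % for dusk, noon and dawn.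

The flasks give 32.8 %, 42.0 % and 44.6 %, so the forecast held within its margin.

    complex with one exchanged + incoming ligand ⇌ leaving ligand + complex with two exchanged (K = 9.30, k = 0.00580 M⁻¹ min⁻¹)
    2 incoming ligand → self-condensation product (k = 0.0300 M⁻¹ min⁻¹)
    leaving ligand → by-product carried off (k = 7.20 × 10⁻⁴ min⁻¹)
    complex with one exchanged → over-reaction product (k = 1.10 × 10⁻⁶ min⁻¹)
    starting complex + incoming ligand ⇌ leaving ligand + complex with one exchanged (K = 46.0, k = 0.0200 M⁻¹ min⁻¹)

Watch two clocks: at dusk the first exchange relaxes with a half-life of 1.66 d at the asked time, about the size of the half-clock and shorter than the 10.2 d of the second exchange, which is long against the run of 3.0 d. In the noon flask the half-clock scaled to its charge is 0.777 d, and its complex with one exchanged stands at 42.0 % after 3.00 d and at 44.4 % after 30.0 d.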